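**Retrosynthetic overview**
1. Target ⇐ acid unmasking of a C14 acetal and a C15 silyl ether ⇐ ring-closing metathesis at C1=C10, which forms the ten-membered ring last.
2. C7–C8 ⇐ Barbier allylation of a 3-(bromomethyl)butenolide with a β,γ-unsaturated aldehyde; C8 ester ⇐ Mitsunobu inversion with (2S)-2-methylbutanoic acid.
3. Butenolide (first ring of the target) ⇐ asymmetric Ni/Cr coupling of a dienal with a β-iodoacrylate, which sets C6.
4. Dienal ⇐ key step: Birch dearomatisation of 4-methoxybenzyl alcohol; the cyclohexenone ring fixes C3 and C6 cis on C4=C5 and is then unzipped by Baeyer–Villiger oxidation, reduction and Wittig methylenation.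
5. Ring order: benzene → cyclohexenone → oxepinone (opened) → butenolide → cyclodecadiene.

Assumption: atom labels C1–C15 follow germacrane numbering (C6 lactone O–CH, C7 ring-fusion CH, C8 ester CH, C14 CHO, C15 CH2OH), and 2-bromo-3,3-diethoxyprop-1-ene and the Kishi-type chiral sulfonamide ligand are taken as purchasable.

**Step 1**
Reactants: 1 4-methoxybenzyl alcohol
Product: 3 4-(hydroxymethyl)cyclohex-3-en-1-one, via dienyl methyl ether 2 (not isolated)
Conditions: Li (5 equiv), NH3(l)/THF, t-BuOH, −78 to −33 °C; NH4Cl; then oxalic acid (0.2 equiv), MeOH/H2O, rt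
Reagents that add atoms: water, O
Why: Birch reduction of the arene as its lithium benzylic alkoxide (which suppresses C–O hydrogenolysis) gives the 1-methoxy-1,4-diene, and mild enol ether hydrolysis leaves the β,γ-double bond in place, so the ring now holds the future C3 and C6 cis on the C4=C5 olefin.

**Step 2**
Reactants: 3 4-(hydroxymethyl)cyclohex-3-en-1-one
Product: 4 4-{[tert-butyl(dimethyl)silyl]oxymethyl}cyclohex-3-en-1-one
Conditions: TBSCl (1.1 equiv), imidazole (2 equiv), DMF, 0 °C to rt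
Reagents that add atoms: tert-butyldimethylsilyl chloride, CC(C)(C)[Si](C)(C)Cl
Why: Silyl ether formation at the primary alcohol protects C15–OH for the oxidations that follow.

**Step 3**
Reactants: 4 4-{[tert-butyl(dimethyl)silyl]oxymethyl}cyclohex-3-en-1-one
Product: 5 5-{[tert-butyl(dimethyl)silyl]oxymethyl}-4,7-dihydrooxepin-2(3H)-one
Conditions: Me3SiOOSiMe3 (1.5 equiv), TMSOTf (0.1 equiv), CH2Cl2, −78 to −40 °C
Reagents that add atoms: bis(trimethylsilyl) peroxide, C[Si](C)(C)OO[Si](C)(C)C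
Why: Baeyer–Villiger oxidation in which the allylic CH2 migrates in preference to the plain CH2 and the silyl peroxide does not epoxidise the trisubstituted alkene, so the ring oxygen ends on the future C6 and the carbonyl is the future C1.

**Step 4**
Reactants: 5 5-{[tert-butyl(dimethyl)silyl]oxymethyl}-4,7-dihydrooxepin-2(3H)-one
Product: 7 (2E)-3-{[tert-butyl(dimethyl)silyl]oxymethyl}hepta-2,6-dien-1-ol, via lactol 6 (not isolated)
Conditions: DIBAL-H (i-Bu2AlH, 1.1 equiv), CH2Cl2, −78 °C; aqueous potassium sodium tartrate; crude lactol, Ph3PCH3Br (3 equiv), KOt-Bu (3 equiv), THF, 0 °C to rt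
Reagents that add atoms: methyltriphenylphosphonium bromide, C[P+](c1ccccc1)(c1ccccc1)c1ccccc1.[Br-]
Why: Partial reduction of the lactone to the lactol and Wittig methylenation of its open hydroxy-aldehyde form give the C1 vinyl group and free the C6 allylic alcohol, with the ring-derived olefin geometry (CH2OH cis to the butenyl chain) unchanged.

**Step 5**
Reactants: 7 (2E)-3-{[tert-butyl(dimethyl)silyl]oxymethyl}hepta-2,6-dien-1-ol
Product: 8 (2E)-3-{[tert-butyl(dimethyl)silyl]oxymethyl}hepta-2,6-dienal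
Conditions: activated MnO2 (15 equiv), CH2Cl2, rt
Reagents that add atoms: none
Why: Manganese dioxide oxidation is selective for the primary allylic alcohol and is neutral, so the trisubstituted double bond is not isomerised.

**Step 6**
Reactants: 9 methyl propiolate; 10 formaldehyde (used as paraformaldehyde)
Product: 11 methyl (2Z)-2-(hydroxymethyl)-3-iodoprop-2-enoate
Conditions: MgI2 (1.2 equiv), CH2Cl2, 0 °C; aqueous work-up
Reagents that add atoms: magnesium iodide, [Mg+2].[I-].[I-]
Why: Iodo-aldol (β-iodo Morita–Baylis–Hillman) reaction: iodide adds to the propiolate, the magnesium allenolate is trapped by formaldehyde at the α-carbon, and kinetic control at 0 °C gives the isomer with iodine cis to the ester.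

**Step 7**
Reactants: 8 (2E)-3-{[tert-butyl(dimethyl)silyl]oxymethyl}hepta-2,6-dienal; 11 methyl (2Z)-2-(hydroxymethyl)-3-iodoprop-2-enoate
Product: 13 (5R)-3-(hydroxymethyl)-5-[(1E)-2-{[tert-butyl(dimethyl)silyl]oxymethyl}hexa-1,5-dien-1-yl]furan-2(5H)-one, via hydroxy ester 12 (not isolated)
Conditions: CrCl2 (10 mol %), Kishi-type chiral oxazoline–sulfonamide ligand (11 mol %, enantiomer giving 5R), proton sponge (11 mol %), NiCl2 (2 mol %), Mn powder (2 equiv), Cp2ZrCl2 (1.1 equiv), LiCl (2 equiv), MeCN, rt; aqueous work-up, silica gel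
Reagents that add atoms: none
Why: Catalytic asymmetric Nozaki–Hiyama–Kishi coupling: nickel activates the vinyl iodide, the chiral trivalent-chromium alkenyl species adds to one face of the enal to set C6 as R, and the resulting (Z)-γ-hydroxy enoate lactonises to the butenolide.

**Step 8**
Reactants: 13 (5R)-3-(hydroxymethyl)-5-[(1E)-2-{[tert-butyl(dimethyl)silyl]oxymethyl}hexa-1,5-dien-1-yl]furan-2(5H)-one
Product: 14 (5R)-3-(bromomethyl)-5-[(1E)-2-{[tert-butyl(dimethyl)silyl]oxymethyl}hexa-1,5-dien-1-yl]furan-2(5H)-one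
Conditions: CBr4 (1.2 equiv), PPh3 (1.2 equiv), CH2Cl2, 0 °C
Reagents that add atoms: carbon tetrabromide, BrC(Br)(Br)Br
Why: Appel bromination turns the primary allylic alcohol into the allylic bromide needed for the Barbier step and does not touch the stereocentre.

**Step 9**
Reactants: 15 2-bromo-3,3-diethoxyprop-1-ene; 16 oxirane
Product: 18 3-(diethoxymethyl)but-3-en-1-ol, via vinyllithium 17 (not isolated)
Conditions: t-BuLi (2.0 equiv), Et2O, −78 °C; then oxirane, −78 to 0 °C; aqueous work-up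
Reagents that add atoms: none
Why: Bromine–lithium exchange gives the α-lithiated acrolein acetal, which opens oxirane by SN2 attack to give the homoallylic alcohol carrying the masked C14 aldehyde.

**Step 10**
Reactants: 18 3-(diethoxymethyl)but-3-en-1-ol
Product: 19 3-(diethoxymethyl)but-3-enal
Conditions: TEMPO (10 mol %), PhI(OAc)2 (1.1 equiv), CH2Cl2, 0 °C to rt; used crude
Reagents that add atoms: none
Why: Oxoammonium (TEMPO) oxidation stops at the aldehyde under mild conditions, so the β,γ-double bond does not move into conjugation.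

**Step 11**
Reactants: 14 (5R)-3-(bromomethyl)-5-[(1E)-2-{[tert-butyl(dimethyl)silyl]oxymethyl}hexa-1,5-dien-1-yl]furan-2(5H)-one; 19 3-(diethoxymethyl)but-3-enal
Product: 21 (4R,5R)-4-[(1S)-3-(diethoxymethyl)-1-hydroxybut-3-en-1-yl]-3-methylidene-5-[(1E)-2-{[tert-butyl(dimethyl)silyl]oxymethyl}hexa-1,5-dien-1-yl]oxolan-2-one, via allylzinc bromide 20 (not isolated)
Conditions: Zn dust (3 equiv), THF/sat. aq. NH4Cl (2:1), 0 °C
Reagents that add atoms: none
Why: Barbier allylation in which the allylzinc reacts at its γ-carbon (C7) on the face away from the C6 side chain to give the trans lactone with the exocyclic methylene, and a chair-like six-membered transition state with the aldehyde chain equatorial gives the 7,8-anti carbinol (8S, the epimer that the next step inverts).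

**Step 12**
Reactants: 21 (4R,5R)-4-[(1S)-3-(diethoxymethyl)-1-hydroxybut-3-en-1-yl]-3-methylidene-5-[(1E)-2-{[tert-butyl(dimethyl)silyl]oxymethyl}hexa-1,5-dien-1-yl]oxolan-2-one; 22 (2S)-2-methylbutanoic acid
Product: 23 (1R)-3-(diethoxymethyl)-1-{(2R,3R)-4-methylidene-5-oxo-2-[(1E)-2-{[tert-butyl(dimethyl)silyl]oxymethyl}hexa-1,5-dien-1-yl]oxolan-3-yl}but-3-en-1-yl (2S)-2-methylbutanoate
Conditions: PPh3 (2 equiv), DIAD (2 equiv), toluene, 0 °C to rt
Reagents that add atoms: none
Why: Mitsunobu esterification goes by SN2 displacement of the alkoxyphosphonium group, so the carboxylate inverts C8 from S to the required R while the α-centre of the acid is not touched.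

**Step 13**
Reactants: 23 (1R)-3-(diethoxymethyl)-1-{(2R,3R)-4-methylidene-5-oxo-2-[(1E)-2-{[tert-butyl(dimethyl)silyl]oxymethyl}hexa-1,5-dien-1-yl]oxolan-3-yl}but-3-en-1-yl (2S)-2-methylbutanoate
Product: 24 (3aR,4R,6E,10E,11aR)-6-(diethoxymethyl)-10-{[tert-butyl(dimethyl)silyl]oxymethyl}-3-methylidene-2-oxo-2,3,3a,4,5,8,9,11a-octahydrocyclodeca[b]furan-4-yl (2S)-2-methylbutanoate
Conditions: second-generation Hoveyda–Grubbs catalyst RuCl2(H2IMes)(=CH-C6H4-2-O-i-Pr) (10 mol %), toluene (1 mM), 80 °C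
Reagents that add atoms: none
Why: Ring-closing metathesis starts at the terminal vinyl group and closes onto the 1,1-disubstituted acetal-bearing olefin, and the trans-fused lactone with the existing cis C4=C5 unit favours the least strained cis,cis-cyclodeca-1,5-diene, in which C2 and C9 are cis.

**Step 14**
Reactants: 24 (3aR,4R,6E,10E,11aR)-6-(diethoxymethyl)-10-{[tert-butyl(dimethyl)silyl]oxymethyl}-3-methylidene-2-oxo-2,3,3a,4,5,8,9,11a-octahydrocyclodeca[b]furan-4-yl (2S)-2-methylbutanoate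
Product: 25 (3aR,4R,6E,10E,11aR)-6-formyl-10-(hydroxymethyl)-3-methylidene-2-oxo-2,3,3a,4,5,8,9,11a-octahydrocyclodeca[b]furan-4-yl (2S)-2-methylbutanoate
Conditions: TsOH·H2O (0.3 equiv), THF/H2O (4:1), rt
Reagents that add atoms: water, O
Why: Mild acid hydrolysis converts the diethyl acetal into the conjugated C14 aldehyde and cleaves the primary silyl ether to the C15 alcohol, and the enal settles in its more stable geometry with C2 trans to CHO, which is the one required.

**Compound list**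
1 | 4-methoxybenzyl alcohol | COc1ccc(CO)cc1 | starting material
2 | (4-methoxycyclohexa-1,4-dien-1-yl)methanol | COC1=CCC(CO)=CC1 | intermediate
3 | 4-(hydroxymethyl)cyclohex-3-en-1-one | O=C1CC=C(CO)CC1 | intermediate
4 | 4-{[tert-butyl(dimethyl)silyl]oxymethyl}cyclohex-3-en-1-one | O=C1CC=C(CO[Si](C)(C)C(C)(C)C)CC1 | intermediate
5 | 5-{[tert-butyl(dimethyl)silyl]oxymethyl}-4,7-dihydrooxepin-2(3H)-one | O=C1CCC(CO[Si](C)(C)C(C)(C)C)=CCO1 | intermediate
6 | 5-{[tert-butyl(dimethyl)silyl]oxymethyl}-2,3,4,7-tetrahydrooxepin-2-ol | OC1CCC(CO[Si](C)(C)C(C)(C)C)=CCO1 | intermediate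
7 | (2E)-3-{[tert-butyl(dimethyl)silyl]oxymethyl}hepta-2,6-dien-1-ol | OC/C=C(/CO[Si](C)(C)C(C)(C)C)CCC=C | intermediate
8 | (2E)-3-{[tert-butyl(dimethyl)silyl]oxymethyl}hepta-2,6-dienal | O=C/C=C(/CO[Si](C)(C)C(C)(C)C)CCC=C | intermediate
9 | methyl propiolate | COC(=O)C#C | starting material
10 | formaldehyde | C=O | starting material
11 | methyl (2Z)-2-(hydroxymethyl)-3-iodoprop-2-enoate | OC/C(C(=O)OC)=C/I | intermediate
12 | methyl (2Z,4R,5E)-4-hydroxy-2-(hydroxymethyl)-6-{[tert-butyl(dimethyl)silyl]oxymethyl}deca-2,5,9-trienoate | COC(=O)/C(CO)=C\[C@H](O)/C=C(/CO[Si](C)(C)C(C)(C)C)CCC=C | intermediate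
13 | (5R)-3-(hydroxymethyl)-5-[(1E)-2-{[tert-butyl(dimethyl)silyl]oxymethyl}hexa-1,5-dien-1-yl]furan-2(5H)-one | OCC1=C[C@@H](/C=C(/CO[Si](C)(C)C(C)(C)C)CCC=C)OC1=O | intermediate
14 | (5R)-3-(bromomethyl)-5-[(1E)-2-{[tert-butyl(dimethyl)silyl]oxymethyl}hexa-1,5-dien-1-yl]furan-2(5H)-one | BrCC1=C[C@@H](/C=C(/CO[Si](C)(C)C(C)(C)C)CCC=C)OC1=O | intermediate
15 | 2-bromo-3,3-diethoxyprop-1-ene | C=C(Br)C(OCC)OCC | starting material
16 | oxirane | C1CO1 | starting material
17 | (3,3-diethoxyprop-1-en-2-yl)lithium | [Li]C(=C)C(OCC)OCC | intermediate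
18 | 3-(diethoxymethyl)but-3-en-1-ol | OCCC(=C)C(OCC)OCC | intermediate
19 | 3-(diethoxymethyl)but-3-enal | O=CCC(=C)C(OCC)OCC | intermediate
20 | {[(5R)-2-oxo-5-[(1E)-2-{[tert-butyl(dimethyl)silyl]oxymethyl}hexa-1,5-dien-1-yl]-2,5-dihydrofuran-3-yl]methyl}zinc bromide | Br[Zn]CC1=C[C@@H](/C=C(/CO[Si](C)(C)C(C)(C)C)CCC=C)OC1=O | intermediate
21 | (4R,5R)-4-[(1S)-3-(diethoxymethyl)-1-hydroxybut-3-en-1-yl]-3-methylidene-5-[(1E)-2-{[tert-butyl(dimethyl)silyl]oxymethyl}hexa-1,5-dien-1-yl]oxolan-2-one | C=C1C(=O)O[C@H](/C=C(/CO[Si](C)(C)C(C)(C)C)CCC=C)[C@H]1[C@@H](O)CC(=C)C(OCC)OCC | intermediate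
22 | (2S)-2-methylbutanoic acid | OC(=O)[C@@H](C)CC | starting material
23 | (1R)-3-(diethoxymethyl)-1-{(2R,3R)-4-methylidene-5-oxo-2-[(1E)-2-{[tert-butyl(dimethyl)silyl]oxymethyl}hexa-1,5-dien-1-yl]oxolan-3-yl}but-3-en-1-yl (2S)-2-methylbutanoate | C=C1C(=O)O[C@H](/C=C(/CO[Si](C)(C)C(C)(C)C)CCC=C)[C@H]1[C@H](OC(=O)[C@@H](C)CC)CC(=C)C(OCC)OCC | intermediate
24 | (3aR,4R,6E,10E,11aR)-6-(diethoxymethyl)-10-{[tert-butyl(dimethyl)silyl]oxymethyl}-3-methylidene-2-oxo-2,3,3a,4,5,8,9,11a-octahydrocyclodeca[b]furan-4-yl (2S)-2-methylbutanoate | C=C1C(=O)O[C@@H]2/C=C(/CO[Si](C)(C)C(C)(C)C)CC/C=C(/C(OCC)OCC)C[C@@H](OC(=O)[C@@H](C)CC)[C@@H]12 | intermediate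
25 | (3aR,4R,6E,10E,11aR)-6-formyl-10-(hydroxymethyl)-3-methylidene-2-oxo-2,3,3a,4,5,8,9,11a-octahydrocyclodeca[b]furan-4-yl (2S)-2-methylbutanoate | C=C1C(=O)O[C@@H]2/C=C(/CO)CC/C=C(/C=O)C[C@@H](OC(=O)[C@@H](C)CC)[C@@H]12 | target

**Step count and risk**
Total: 14 steps. Longest linear sequence: 11 steps (steps 1–5, 7, 8, 11–14).

Step 13 (most likely to fail): closing a ten-membered ring onto a hindered 1,1-disubstituted olefin may give oligomers or the wrong olefin geometry. The fallback sets out from 14 and 19 and comes back at 24. Cross-metathesis with the second-generation Grubbs catalyst RuCl2(H2IMes)(PCy3)(=CHPh) in CH2Cl2 at 40 °C joins the vinyl group of 14 to the 1,1-disubstituted olefin of 19 and gives (5R)-3-(bromomethyl)-5-[(1E,5E)-6-(diethoxymethyl)-8-oxo-2-{[tert-butyl(dimethyl)silyl]oxymethyl}octa-1,5-dien-1-yl]furan-2(5H)-one F1. Zinc in THF/aqueous NH4Cl at 1 mM then closes the ring by an intramolecular Barbier reaction at C7–C8 to (3aR,4S,6E,10E,11aR)-6-(diethoxymethyl)-4-hydroxy-10-{[tert-butyl(dimethyl)silyl]oxymethyl}-3-methylidene-3a,4,5,8,9,11a-hexahydrocyclodeca[b]furan-2(3H)-one F2. The Mitsunobu conditions of step 12 with 22 convert this alcohol into 24.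

Step 7: the enantioselectivity of the Ni/Cr coupling is untested for a β-iodoacrylate with an enal. The fallback sets out from 8 and 9 and comes back at 13. Addition of methyl propiolate 9 to 8 with Me2Zn and a ProPhenol ligand gives methyl (4R,5E)-4-hydroxy-6-{[tert-butyl(dimethyl)silyl]oxymethyl}deca-5,9-dien-2-ynoate F3. Semihydrogenation over Pd/CaCO3 poisoned with Pb(OAc)2 and quinoline gives the (Z)-enoate, which lactonises to (5S)-5-[(1E)-2-{[tert-butyl(dimethyl)silyl]oxymethyl}hexa-1,5-dien-1-yl]furan-2(5H)-one F4 (same spatial arrangement as 13; only the CIP priorities change). Morita–Baylis–Hillman hydroxymethylation of this butenolide with aqueous formaldehyde 10 and imidazole gives 13.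

Step 12: Mitsunobu inversion of a hindered homoallylic alcohol with a weakly acidic aliphatic acid may be slow or give elimination. The fallback sets out from 21 and comes back at 23. Chloromethanesulfonyl chloride and pyridine give the chloromethanesulfonate ester of 21 (all centres as in 21) F5, and caesium (2S)-2-methylbutanoate (from 22 and Cs2CO3) with 18-crown-6 in toluene displaces it with inversion to give 23. The Barbier selectivity in step 11 is predicted, not measured; if the 8R carbinol forms instead, plain carbodiimide esterification with retention replaces step 12.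

**Further compounds**
F1 | step 13 | (5R)-3-(bromomethyl)-5-[(1E,5E)-6-(diethoxymethyl)-8-oxo-2-{[tert-butyl(dimethyl)silyl]oxymethyl}octa-1,5-dien-1-yl]furan-2(5H)-one | BrCC1=C[C@@H](/C=C(/CO[Si](C)(C)C(C)(C)C)CC/C=C(/C(OCC)OCC)CC=O)OC1=O
F2 | step 13 | (3aR,4S,6E,10E,11aR)-6-(diethoxymethyl)-4-hydroxy-10-{[tert-butyl(dimethyl)silyl]oxymethyl}-3-methylidene-3a,4,5,8,9,11a-hexahydrocyclodeca[b]furan-2(3H)-one | C=C1C(=O)O[C@@H]2/C=C(/CO[Si](C)(C)C(C)(C)C)CC/C=C(/C(OCC)OCC)C[C@H](O)[C@@H]12
F3 | step 7 | methyl (4R,5E)-4-hydroxy-6-{[tert-butyl(dimethyl)silyl]oxymethyl}deca-5,9-dien-2-ynoate | COC(=O)C#C[C@H](O)/C=C(/CO[Si](C)(C)C(C)(C)C)CCC=C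
F4 | step 7 | (5S)-5-[(1E)-2-{[tert-butyl(dimethyl)silyl]oxymethyl}hexa-1,5-dien-1-yl]furan-2(5H)-one | O=C1C=C[C@@H](/C=C(/CO[Si](C)(C)C(C)(C)C)CCC=C)O1
F5 | step 12 | chloromethanesulfonate ester of 21 (all centres as in 21) | C=C1C(=O)O[C@H](/C=C(/CO[Si](C)(C)C(C)(C)C)CCC=C)[C@H]1[C@@H](OS(=O)(=O)CCl)CC(=C)C(OCC)OCC
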